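The earlier runs and the new flask come from a simulation for substances that don't exist.

A small charge of protic impurity faces a large charge of starting material, and it is the limiting reagent of the quench. In autumn the protic impurity is 2.00% of the starting material charged. This fraction, impurity charged over starting material charged, is the quench share. It counts one molecule of starting material lost per molecule of impurity.

| flask | starting material | protic impurity | free catalyst | remark | time |
|---|---|---|---|---|---|
| east | 0.050 M | 0.73 mM | 0.5 mol% | run made earlier |  |
| north | 0.050 M | 3 mM | 0.5 mol% | run made earlier |  |
| autumn | 0.050 M | 1.00 mM | 0.5 mol% |  | 5.0 h |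
| dawn | 0.050 M | 2.00 mM | 0.5 mol% |  | 5.0 h |
| winter | 0.050 M | 4.00 mM | 0.5 mol% |  | 5.0 h |

| run | time / h | product / % | starting material / % |
|---|---|---|---|
| east | 0.133 | 10.9 | 86.6 |
| east | 0.417 | 36.3 | 63.2 |
| east | 0.667 | 52.0 | 45.4 |
| east | 1.00 | 70.0 | 29.1 |
| east | 1.50 | 86.0 | 11.7 |
| east | 2.00 | 93.4 | 5.0 |
| east | 2.50 | 97.4 | 1.6 |
| north | 0.333 | 27.7 | 65.4 |
| north | 0.667 | 50.9 | 42.4 |
| north | 1.00 | 67.6 | 25.5 |
| north | 1.33 | 79.3 | 15.6 |
| north | 2.00 | 90.0 | 2.8 |
| north | 2.50 | 92.0 | 1.6 |

(each reading ± 0.5 percentage points)

- the numbers in the tables scatter with a standard deviation of 0.5 percentage points
- steps that have been proposed: starting material + free catalyst -> catalyst intermediate A; catalyst intermediate A <-> catalyst intermediate B; catalyst intermediate B <-> free catalyst + product; starting material + protic impurity -> quenched substrate; 2 free catalyst <-> resting dimer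
- "hardly changes" means that all values lie within two and a half points (for a concentration: within two and a half percent of the largest)

- amount of product at the end, in percent of the starting material charged for autumn, dawn, winter, in this order
- the course of these numbers from the first flask to the last (rises all the way / falls, then rises / hardly changes / falls all the way / rises, then falls)

The opposite outcome, a flat row, asks for a loss that does not grow with the impurity. One way to that is a protic impurity that stays unreacted while the starting material disappears past it. The readings stand far from that. In north the quench share is 6.00%. The part of the charge missing from product and starting material reads 6.90% at 0.333 h, with 65.4% starting material still present. At 2.50 h it reads 6.40%, with 1.6% present. Within the scatter, the missing part in north stands at its level by the first reading and does not grow after it. In east, with a share of 1.46%, the last reading of the missing part is 1.00%, less than in north.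

In east and north, a molecule of starting material that escapes the impurity appears as product. East holds 1.6% starting material at 2.50 h, half of the time asked. Product at 1.00 h reads 70.0% in east and 67.6% in north, so the catalyst still turns with more impurity present.

The reckoning here is product = charge minus quench share. With 4.00% for dawn and 8.00% for winter, it gives 98.0%, 96.0% and 92.0%.

The forecast gives 97.8%, 91.8% and 83.8%, and says the row falls all the way. Its stated ground is “about 100 minus 2 per mM of impurity”. It matches this reckoning closely in autumn, but stands lower in dawn and in winter.

The flasks give 97.9%, 95.9% and 91.9%, and the row falls all the way.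

starting material + free catalyst → catalyst intermediate A (k = 13000 M⁻¹ h⁻¹); catalyst intermediate A ⇌ catalyst intermediate B (K = 1.80, k = 2800 h⁻¹); catalyst intermediate B ⇌ free catalyst + product (K = 0.180 M, k = 450 h⁻¹); starting material + protic impurity → quenched substrate (k = 250 M⁻¹ h⁻¹); 2 free catalyst ⇌ resting dimer (K = 3000 M⁻¹, k = 480 M⁻¹ h⁻¹) At 5.00 h winter holds 8.00% quenched substrate, with 0.020% of its own charge of protic impurity left. Taken from the charge, the quench share leaves 98.0% for autumn, which stands at 97.9%. It leaves 96.0% for dawn, which stands at 95.9%, and 92.0% for winter, which stands at 91.9%.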